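**Strategy.** Ring C of the isoflavanone is opened at C2–C3. C2 is an unsubstituted O1–CH2 carbon standing in a 1,6 relation to C3 (C3–C4–C4a–C8a–O1–C2), so it is carried as the methyl ether of ring A, and C3 as a diazo carbon between ring B and the C4 ketone. A chiral dirhodium carboxylate turns this α-aryl-α-diazo ketone into a carbene that inserts into a methoxy C–H bond; that single operation forms C2–C3, closes the pyranone ring and sets the C3 stereocentre. The precursor is a 2-diazo-1,2-diarylethanone with all four phenols as TIPS ethers, assembled by palladium-catalysed α-arylation of a ring A acetophenone with a geranylated ring B bromide and diazo transfer.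

Key step: step 11

Assumption: Rh2(S-PTTL)4 is taken to deliver the (R)-configuration at C3; should the sense prove opposite, the mirror-image catalyst Rh2(R-PTTL)4 would be used with no other change.

Remark on protecting groups: all four phenols are carried as triisopropylsilyl (TIPS) ethers. The oxygens next to the ketone, the enolised carbon and the metalated carbon must resist base and anionic silyl migration. None of them may offer a C–H bond on an oxygen-bearing carbon to the carbene.

Step 1
Reactants: 1 2-methylresorcinol (2-methylbenzene-1,3-diol)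
Product: 2 1,3-bis(methoxymethoxy)-2-methylbenzene
Conditions: MOMCl (2.5 equiv), i-Pr2NEt, CH2Cl2, 0 °C → rt
Reagents that add atoms: chloromethyl methyl ether, COCCl
Why: Williamson-type O-alkylation of both phenols with the reactive α-chloro ether gives acetal ethers that survive borylation, base and organolithium chemistry and later direct ortho-lithiation.

Step 2
Reactants: 2 1,3-bis(methoxymethoxy)-2-methylbenzene
Product: 4 3,5-bis(methoxymethoxy)-4-methylphenol, via aryl pinacol boronate 3 (not isolated)
Conditions: [Ir(OMe)(cod)]2 (1.5 mol%), 4,4'-di-tert-butyl-2,2'-bipyridine (3 mol%), B2pin2 (1.0 equiv), THF, 80 °C; then aq. NaOH, 30% H2O2, 0 °C → rt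
Reagents that add atoms: hydrogen peroxide, OO
Why: Sterically governed iridium-catalysed aromatic C–H borylation takes the only ring C–H without an ortho substituent (para to the methyl group), and alkaline peroxide oxidation of the C–B bond (aryl shift from boron to oxygen) should give the mirror-symmetric phenol in one pot.

Step 3
Reactants: 4 3,5-bis(methoxymethoxy)-4-methylphenol
Product: 5 5-methoxy-1,3-bis(methoxymethoxy)-2-methylbenzene
Conditions: MeI, K2CO3, acetone, reflux
Reagents that add atoms: iodomethane, CI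
Why: Williamson methylation of the single free phenol installs the methyl group that later becomes C2 and keeps the mirror symmetry of the ring.

Step 4
Reactants: 5 5-methoxy-1,3-bis(methoxymethoxy)-2-methylbenzene
Product: 8 1-[6-methoxy-2,4-bis(methoxymethoxy)-3-methylphenyl]ethanone, via aryllithium 6 (not isolated), via lithium hemiaminal adduct 7 (not isolated)
Conditions: n-BuLi (1.1 equiv), THF, 0 °C; MeC(O)N(OMe)Me, −78 → 0 °C; then H2O
Reagents that add atoms: N-methoxy-N-methylacetamide, CC(=O)N(C)OC
Why: Directed ortho-metalation occurs at either of the two equivalent ring positions flanked by the methoxy and a methoxymethoxy group, and the aryllithium acylates once because the chelated tetrahedral adduct persists until the quench (Weinreb ketone synthesis), so the later 6-methyl pattern is fixed by symmetry.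

Step 5
Reactants: 8 1-[6-methoxy-2,4-bis(methoxymethoxy)-3-methylphenyl]ethanone
Product: 9 1-(2,4-dihydroxy-6-methoxy-3-methylphenyl)ethanone
Conditions: 3 M aq. HCl, MeOH, 50 °C
Reagents that add atoms: none
Why: Acid-catalysed acetal exchange with methanol removes both methoxymethyl groups while the aryl methyl ether and the ketone are untouched.

Step 6
Reactants: 9 1-(2,4-dihydroxy-6-methoxy-3-methylphenyl)ethanone
Product: 10 1-[6-methoxy-3-methyl-2,4-bis(triisopropylsilyloxy)phenyl]ethanone
Conditions: TIPSOTf (2.3 equiv), 2,6-lutidine, CH2Cl2, −20 → 0 °C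
Reagents that add atoms: triisopropylsilyl trifluoromethanesulfonate, CC(C)[Si](OS(=O)(=O)C(F)(F)F)(C(C)C)C(C)C
Why: O-silylation with a silyl triflate and a hindered weak base reaches even the hydrogen-bonded, flanked phenol, giving TIPS ethers that resist base and anionic O→O silyl migration in the enolate steps and later shield the ortho oxygen from the carbene.

Step 7
Reactants: 11 4,6-dibromoresorcinol (4,6-dibromobenzene-1,3-diol)
Product: 12 1,5-dibromo-2,4-bis(triisopropylsilyloxy)benzene
Conditions: TIPSOTf (2.3 equiv), 2,6-lutidine, CH2Cl2, 0 °C → rt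
Reagents that add atoms: triisopropylsilyl trifluoromethanesulfonate, CC(C)[Si](OS(=O)(=O)C(F)(F)F)(C(C)C)C(C)C
Why: O-silylation of both phenols gives bulky silyl ethers that tolerate halogen–metal exchange at low temperature and are already the protecting groups needed in the key step.

Step 8
Reactants: 12 1,5-dibromo-2,4-bis(triisopropylsilyloxy)benzene; 13 geranyl bromide ((2E)-1-bromo-3,7-dimethylocta-2,6-diene)
Product: 16 1-bromo-5-[(2E)-3,7-dimethylocta-2,6-dien-1-yl]-2,4-bis(triisopropylsilyloxy)benzene, via aryllithium 14 (not isolated), via arylcopper 15 (not isolated)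
Conditions: n-BuLi (1.0 equiv), THF, −78 °C; CuBr·SMe2 (1.1 equiv), −78 °C; then 13, −78 → 0 °C
Reagents that add atoms: none
Why: Bromine–lithium exchange stops after one bromine because the aryllithium is deactivated towards a second exchange, immediate transmetalation to copper at −78 °C forestalls anionic O→C silyl migration, and the arylcopper displaces the primary allylic bromide at its unsubstituted terminus (SN2 allylation) with the E geometry retained.

Step 9
Reactants: 10 1-[6-methoxy-3-methyl-2,4-bis(triisopropylsilyloxy)phenyl]ethanone; 16 1-bromo-5-geranyl-2,4-bis(triisopropylsilyloxy)benzene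
Product: 17 2-[5-geranyl-2,4-bis(triisopropylsilyloxy)phenyl]-1-[6-methoxy-3-methyl-2,4-bis(triisopropylsilyloxy)phenyl]ethanone
Conditions: Pd2(dba)3 (2.5 mol%), XPhos (6 mol%), K3PO4 (2.5 equiv), toluene, 90 °C
Reagents that add atoms: none
Why: Palladium-catalysed ketone α-arylation (oxidative addition of the aryl bromide to zerovalent palladium, enolate formation with the mild phosphate base, C–C reductive elimination) should stop at monoarylation because the more acidic product rests as its enolate and the new CH2 is crowded.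

Step 10
Reactants: 17 2-[5-geranyl-2,4-bis(triisopropylsilyloxy)phenyl]-1-[6-methoxy-3-methyl-2,4-bis(triisopropylsilyloxy)phenyl]ethanone
Product: 18 2-diazo-2-[5-geranyl-2,4-bis(triisopropylsilyloxy)phenyl]-1-[6-methoxy-3-methyl-2,4-bis(triisopropylsilyloxy)phenyl]ethanone
Conditions: 4-acetamidobenzenesulfonyl azide (1.3 equiv), DBU (1.5 equiv), MeCN/THF, 0 °C → rt
Reagents that add atoms: 4-acetamidobenzenesulfonyl azide, CC(=O)Nc1ccc(cc1)S(=O)(=O)N=[N+]=[N-]
Why: Regitz diazo transfer to the methylene activated by both the ketone and ring B, in which the amidine-generated enolate attacks the terminal azide nitrogen and the triazene collapses to the diazo ketone and the sulfonamide.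

Step 11
Reactants: 18 2-diazo-2-[5-geranyl-2,4-bis(triisopropylsilyloxy)phenyl]-1-[6-methoxy-3-methyl-2,4-bis(triisopropylsilyloxy)phenyl]ethanone
Product: 19 (3R)-3-[5-geranyl-2,4-bis(triisopropylsilyloxy)phenyl]-6-methyl-5,7-bis(triisopropylsilyloxy)chroman-4-one
Conditions: Rh2(S-PTTL)4 (dirhodium tetrakis[N-phthaloyl-(S)-tert-leucinate], 2 mol%), toluene (0.01 M), 4 Å molecular sieves, slow addition of 18, −20 °C → rt
Reagents that add atoms: none
Why: Rh2(S-PTTL)4 expels N2 from 18 to give an electrophilic aryl/acyl-substituted rhodium carbene at C3, which engages a C–H bond of the ring A methoxy group in a concerted, hydride-transfer-like three-centre transition state that forms C2–C3 and C3–H as the metal leaves. The closest known reaction type is the dirhodium carboxylate-catalysed intramolecular C–H insertion of o-alkoxyaryl diazo ketones to chroman-4-ones, and insertion of aryl-substituted rhodium carbenes into methyl ether C–H bonds is likewise established. Ring C is closed by 1,6-insertion, giving the six-membered pyranone through the C3–C4–C4a–C8a–O1–C2 tether. The only new stereocentre, C3, is set under catalyst control, since the chiral pocket of N-phthaloyl-tert-leucinate ligands decides which face of the carbene carbon receives the hydrogen (C2 is not stereogenic). Site selectivity is required and is built into 18: the O–CH3 hydrogens are the only C–H bonds on an oxygen-bearing carbon, the four TIPS groups block the phenolic oxygens from ylide formation and silyl transfer, and the geranyl alkenes sit meta to the carbene-bearing carbon and cannot reach it within the molecule. Slow addition at high dilution suppresses bimolecular cyclopropanation and carbene dimerisation, an oxonium ylide formed at the methoxy oxygen has no easy shift and should revert to the carbene, and the neutral medium leaves the new α-aryl ketone configurationally intact.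

Step 12
Reactants: 19 (3R)-3-[5-geranyl-2,4-bis(triisopropylsilyloxy)phenyl]-6-methyl-5,7-bis(triisopropylsilyloxy)chroman-4-one
Product: 20 (3R)-3-[5-geranyl-2,4-dihydroxyphenyl]-5,7-dihydroxy-6-methylchroman-4-one (CNP0348256.1)
Conditions: HF·pyridine (excess), pyridine, THF, 0 °C → rt
Reagents that add atoms: none
Why: Fluoride-driven Si–O cleavage in a buffered, weakly acidic medium frees the four phenols without forming phenoxide or enolate, so the base-labile C3 stereocentre and the acid-sensitive geranyl chain should both be spared.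

**Compound list**

1 | 2-methylresorcinol | Cc1c(O)cccc1O | starting material
2 | 1,3-bis(methoxymethoxy)-2-methylbenzene | COCOc1cccc(OCOC)c1C | intermediate
3 | 2-[3,5-bis(methoxymethoxy)-4-methylphenyl]-4,4,5,5-tetramethyl-1,3,2-dioxaborolane | COCOc1cc(B2OC(C)(C)C(C)(C)O2)cc(OCOC)c1C | intermediate
4 | 3,5-bis(methoxymethoxy)-4-methylphenol | COCOc1cc(O)cc(OCOC)c1C | intermediate
5 | 5-methoxy-1,3-bis(methoxymethoxy)-2-methylbenzene | COCOc1cc(OC)cc(OCOC)c1C | intermediate
6 | [6-methoxy-2,4-bis(methoxymethoxy)-3-methylphenyl]lithium | [Li]c1c(OC)cc(OCOC)c(C)c1OCOC | intermediate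
7 | lithium 1-[methoxy(methyl)amino]-1-[6-methoxy-2,4-bis(methoxymethoxy)-3-methylphenyl]ethanolate | CON(C)C(C)(O[Li])c1c(OC)cc(OCOC)c(C)c1OCOC | intermediate
8 | 1-[6-methoxy-2,4-bis(methoxymethoxy)-3-methylphenyl]ethanone | CC(=O)c1c(OC)cc(OCOC)c(C)c1OCOC | intermediate
9 | 1-(2,4-dihydroxy-6-methoxy-3-methylphenyl)ethanone | CC(=O)c1c(OC)cc(O)c(C)c1O | intermediate
10 | 1-[6-methoxy-3-methyl-2,4-bis(triisopropylsilyloxy)phenyl]ethanone | CC(=O)c1c(OC)cc(O[Si](C(C)C)(C(C)C)C(C)C)c(C)c1O[Si](C(C)C)(C(C)C)C(C)C | intermediate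
11 | 4,6-dibromoresorcinol | Oc1cc(O)c(Br)cc1Br | starting material
12 | 1,5-dibromo-2,4-bis(triisopropylsilyloxy)benzene | Brc1cc(Br)c(O[Si](C(C)C)(C(C)C)C(C)C)cc1O[Si](C(C)C)(C(C)C)C(C)C | intermediate
13 | geranyl bromide, (2E)-1-bromo-3,7-dimethylocta-2,6-diene | CC(C)=CCC/C(C)=C/CBr | starting material
14 | [5-bromo-2,4-bis(triisopropylsilyloxy)phenyl]lithium | [Li]c1cc(Br)c(O[Si](C(C)C)(C(C)C)C(C)C)cc1O[Si](C(C)C)(C(C)C)C(C)C | intermediate
15 | [5-bromo-2,4-bis(triisopropylsilyloxy)phenyl]copper | [Cu]c1cc(Br)c(O[Si](C(C)C)(C(C)C)C(C)C)cc1O[Si](C(C)C)(C(C)C)C(C)C | intermediate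
16 | 1-bromo-5-[(2E)-3,7-dimethylocta-2,6-dien-1-yl]-2,4-bis(triisopropylsilyloxy)benzene | CC(C)=CCC/C(C)=C/Cc1cc(Br)c(O[Si](C(C)C)(C(C)C)C(C)C)cc1O[Si](C(C)C)(C(C)C)C(C)C | intermediate
17 | 2-[5-geranyl-2,4-bis(triisopropylsilyloxy)phenyl]-1-[6-methoxy-3-methyl-2,4-bis(triisopropylsilyloxy)phenyl]ethanone | CC(C)=CCC/C(C)=C/Cc1cc(CC(=O)c2c(OC)cc(O[Si](C(C)C)(C(C)C)C(C)C)c(C)c2O[Si](C(C)C)(C(C)C)C(C)C)c(O[Si](C(C)C)(C(C)C)C(C)C)cc1O[Si](C(C)C)(C(C)C)C(C)C | intermediate
18 | 2-diazo-2-[5-geranyl-2,4-bis(triisopropylsilyloxy)phenyl]-1-[6-methoxy-3-methyl-2,4-bis(triisopropylsilyloxy)phenyl]ethanone | CC(C)=CCC/C(C)=C/Cc1cc(C(=[N+]=[N-])C(=O)c2c(OC)cc(O[Si](C(C)C)(C(C)C)C(C)C)c(C)c2O[Si](C(C)C)(C(C)C)C(C)C)c(O[Si](C(C)C)(C(C)C)C(C)C)cc1O[Si](C(C)C)(C(C)C)C(C)C | intermediate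
19 | (3R)-3-[5-geranyl-2,4-bis(triisopropylsilyloxy)phenyl]-6-methyl-5,7-bis(triisopropylsilyloxy)chroman-4-one | CC(C)=CCC/C(C)=C/Cc1cc([C@@H]2COc3cc(O[Si](C(C)C)(C(C)C)C(C)C)c(C)c(O[Si](C(C)C)(C(C)C)C(C)C)c3C2=O)c(O[Si](C(C)C)(C(C)C)C(C)C)cc1O[Si](C(C)C)(C(C)C)C(C)C | intermediate
20 | (3R)-3-[5-geranyl-2,4-dihydroxyphenyl]-5,7-dihydroxy-6-methylchroman-4-one | CC(C)=CCC/C(C)=C/Cc1cc([C@@H]2COc3cc(O)c(C)c(O)c3C2=O)c(O)cc1O | target

**Step count and risk**

Total step count: 12 (ring A: steps 1–6; ring B: steps 7–8; union and endgame: steps 9–12). Longest linear sequence: 10 steps (1–6, then 9–12).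

Steps most likely to fail:

Step 11. The crowded diazo ketone may be decomposed only slowly by the bulky chiral catalyst, and the hydrogen may be delivered to C3 with poor facial discrimination, so that enantiomeric purity is low. Fallback: setting out from 18, the ring is closed with the compact achiral catalyst Rh2(OAc)4 (dirhodium tetraacetate) in CH2Cl2 under the same slow-addition regime, which should give the racemic isoflavanone F1. Preparative chromatography on a polysaccharide-based chiral stationary phase separates 19 from its (3S)-antipode F2. F2 is returned to F1 by base-mediated enolisation (catalytic DBU, toluene, rt) and recycled, so the stereocentre is secured by resolution with racemisation instead of asymmetric induction. The route is rejoined at 19.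

Step 9. Coupling of two hindered, electron-rich partners may be sluggish, with hydrodebromination of 16 and base-induced silyl loss competing. Fallback: setting out from 10 and 16, the C3–aryl bond is formed at the diazo stage without a hot basic enolate step. Ketone 10 is trifluoroacetylated (LiN(SiMe3)2, THF, −78 °C, then CF3CO2CH2CF3) to the diketone 4,4,4-trifluoro-1-[6-methoxy-3-methyl-2,4-bis(triisopropylsilyloxy)phenyl]butane-1,3-dione F3. Deacylative diazo transfer (methanesulfonyl azide, Et3N, H2O, MeCN, rt) converts it into the diazomethyl ketone 2-diazo-1-[6-methoxy-3-methyl-2,4-bis(triisopropylsilyloxy)phenyl]ethanone F4. Bromide 16 is converted by aromatic Finkelstein exchange (CuI, NaI, trans-N,N'-dimethylcyclohexane-1,2-diamine, dioxane, 110 °C) into the iodide 1-geranyl-5-iodo-2,4-bis(triisopropylsilyloxy)benzene F5. Palladium-catalysed C–H arylation of the acyldiazomethane (Pd(PPh3)4, Ag2CO3, Et3N, toluene, rt) joins F4 and F5 and gives 18 directly, bypassing 17 and step 10.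

Step 8. Silicon may migrate from oxygen to the lithiated ortho carbon before transmetalation, or the second bromine may also be exchanged. Fallback: setting out from 11, the organometallic step is run on acetal-protected material that cannot undergo silyl migration. MOMCl and i-Pr2NEt give 1,5-dibromo-2,4-bis(methoxymethoxy)benzene F6. n-BuLi (1.0 equiv, THF, −78 °C) gives the chelated aryllithium [5-bromo-2,4-bis(methoxymethoxy)phenyl]lithium F7, which with 13 and 10 mol% CuBr·SMe2 gives 1-bromo-5-geranyl-2,4-bis(methoxymethoxy)benzene F8. Mild acetal cleavage (catalytic HCl, MeOH, rt → 40 °C, stopped early to avoid chroman formation) gives 4-bromo-6-geranylbenzene-1,3-diol F9. Silylation (TIPSOTf, 2,6-lutidine, CH2Cl2) then rejoins the route at 16.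

**Further compounds**

F1 | step 11 | racemic 3-[5-geranyl-2,4-bis(triisopropylsilyloxy)phenyl]-6-methyl-5,7-bis(triisopropylsilyloxy)chroman-4-one | CC(C)=CCC/C(C)=C/Cc1cc(C2COc3cc(O[Si](C(C)C)(C(C)C)C(C)C)c(C)c(O[Si](C(C)C)(C(C)C)C(C)C)c3C2=O)c(O[Si](C(C)C)(C(C)C)C(C)C)cc1O[Si](C(C)C)(C(C)C)C(C)C
F2 | step 11 | (3S)-3-[5-geranyl-2,4-bis(triisopropylsilyloxy)phenyl]-6-methyl-5,7-bis(triisopropylsilyloxy)chroman-4-one | CC(C)=CCC/C(C)=C/Cc1cc([C@H]2COc3cc(O[Si](C(C)C)(C(C)C)C(C)C)c(C)c(O[Si](C(C)C)(C(C)C)C(C)C)c3C2=O)c(O[Si](C(C)C)(C(C)C)C(C)C)cc1O[Si](C(C)C)(C(C)C)C(C)C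
F3 | step 9 | 4,4,4-trifluoro-1-[6-methoxy-3-methyl-2,4-bis(triisopropylsilyloxy)phenyl]butane-1,3-dione | O=C(CC(=O)C(F)(F)F)c1c(OC)cc(O[Si](C(C)C)(C(C)C)C(C)C)c(C)c1O[Si](C(C)C)(C(C)C)C(C)C
F4 | step 9 | 2-diazo-1-[6-methoxy-3-methyl-2,4-bis(triisopropylsilyloxy)phenyl]ethanone | [N-]=[N+]=CC(=O)c1c(OC)cc(O[Si](C(C)C)(C(C)C)C(C)C)c(C)c1O[Si](C(C)C)(C(C)C)C(C)C
F5 | step 9 | 1-[(2E)-3,7-dimethylocta-2,6-dien-1-yl]-5-iodo-2,4-bis(triisopropylsilyloxy)benzene | CC(C)=CCC/C(C)=C/Cc1cc(I)c(O[Si](C(C)C)(C(C)C)C(C)C)cc1O[Si](C(C)C)(C(C)C)C(C)C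
F6 | step 8 | 1,5-dibromo-2,4-bis(methoxymethoxy)benzene | COCOc1cc(OCOC)c(Br)cc1Br
F7 | step 8 | [5-bromo-2,4-bis(methoxymethoxy)phenyl]lithium | [Li]c1cc(Br)c(OCOC)cc1OCOC
F8 | step 8 | 1-bromo-5-[(2E)-3,7-dimethylocta-2,6-dien-1-yl]-2,4-bis(methoxymethoxy)benzene | CC(C)=CCC/C(C)=C/Cc1cc(Br)c(OCOC)cc1OCOC
F9 | step 8 | 4-bromo-6-[(2E)-3,7-dimethylocta-2,6-dien-1-yl]benzene-1,3-diol | CC(C)=CCC/C(C)=C/Cc1cc(Br)c(O)cc1O
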